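A one-step world E + Q → L keeps what it makes, but the larch run does not: its L reads 86.5 mM at 6.0 min and 70.9 mM at 14 min.

| setting | birch | ash | larch | oak | alder |
|---|---|---|---|---|---|
| E | 100 mM | 50.0 mM | 100 mM | 200 mM | 100 mM |
| Q | 200 mM | 150 mM | 600 mM | 200 mM | 1400 mM |
| time |  |  |  |  | 14 min |

- birch run (time / min: [L] / mM): 2.0: 17.4; 4.0: 28.8; 6.0: 42.9; 8.0: 51.4; 10: 54.6; 12: 58.7; 14: 60.3
- ash run (time / min: [L] / mM): 2.0: 4.2; 4.0: 11.0; 6.0: 14.7; 8.0: 19.0; 10: 21.3; 12: 23.2; 14: 24.8
- larch run (time / min: [L] / mM): 2.0: 67.2; 4.0: 85.7; 6.0: 86.5; 8.0: 83.7; 10: 80.3; 12: 75.1; 14: 70.9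
- oak run (time / min: [L] / mM): 2.0: 35.6; 4.0: 65.7; 6.0: 84.8; 8.0: 98.6; 10: 107.0; 12: 108.5; 14: 112.6

(readings scatter by 1 mM)

- Overall: E + Q -> L.
- Constant volume, constant temperature.
- "The second partner" is Q.
- An order is taken over about fifteen percent of the charge, up and down.

1. order of the initial rate in [E], near the charge of the birch run, the rate being that where two percent of its E are L (one fixed amount of L, the same in the runs compared)
2. order of the initial rate in [Q], near the charge of the birch run, the rate being that where two percent of its E are L
3. L in the alder run at 14 min, as a share of the E charged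

My reckoning for the alder run rests on two times. The make time τm is the mean time at which E becomes L. With Q in excess, E falls roughly pseudo-first-order, and the first larch reading, 67.2 mM at 2.0 min, gives τm = 1.79 min. The loss time τl, the time in which L falls by a factor e with no E left to replace it, is 36.2 min, as read from larch after 8.0 min, when about 1.16 % of its E should remain.

The first birch reading gives τm = 10.5 min, so larch makes L 5.87 times as fast on 3.00 times the Q. Scaling τm in simple proportion to Q is therefore cautious, and it gives about 0.769 min for alder. Now replace the curve of making by one instant at its mean. The error in ln L is half the square of τm/τl = 0.0213, about 0.0226 %. Alder then keeps 69.4 % of its charge at 14 min, if τl does not depend on Q, which these runs leave untested.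

The forecast gave orders of 1 in E and 1.8 in Q and, lower than my figure, 52 % for alder (30 % to 72 %), saying “The stalling in birch and oak suggests something between these”.

The flask gives orders of 1.0 and 1.5, and 68.1 %.

    E + Q → L (0.2550 L mol⁻¹ min⁻¹)
    E + 2 Q → L + Q (1.008 L² mol⁻² min⁻¹)
    E + Q + L → 2 L (6.780 L² mol⁻² min⁻¹)
    L → Ek (0.02820 min⁻¹)

In the alder run, E was the limiting reagent, at 100 mM against 1400 mM of Q. It turned to L while Q stayed above 1.30 M, the first two steps alone giving a mean time near 0.429 min, far shorter than τl. L → Ek, with 1/k4 = 35.5 min, then ran through about 0.383 such times, the path through E + Q + L making no difference, and at 14 min L stood at 68.1 % of the E charged.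

The numbers in the tables were generated by integration with made-up constants, and the scatter is random.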